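**Plan**
- Retrosynthesis: the three phenol benzyl ethers come off last. Ring B (C1' carries the bridge CH2, C2' OH, C3' CH3, C4' OH, C5' propanoyl, C6' OH) is cut at C3'–C4' and C5'–C6'. The CH2–C1' bond is then cut back to a ring A benzylic bromide and methyl 3-oxopentanoate.
- Enabling feature: C6'–C1'–C2'–C3' has the carbon and oxygen pattern of a 2-substituted methyl 3-oxopentanoate (ester carbon = C6', ketone carbon = C2', ethyl CH2 = C3'). C4'(O)–C5'(propanoyl) is a propanoyl-substituted ynol ether.
- Forward: ring A is built from 2-methylphloroglucinol (C-butanoylation, 4-O-methylation, C5 formylation, benzylation), turned into the benzylic bromide and joined to methyl 3-oxopentanoate. Two-stage silylation gives the 1-methoxy-1,3-bis(silyloxy)diene.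
- Ring B, the only ring made in the route, closes by (4+2) cycloaddition with 1-(benzyloxy)pent-1-yn-3-one and loss of methanol. One hydrogenolysis then frees all phenols.
- Stereochemistry: the target has no stereocentre. The racemic centre of the keto ester, the enol ether geometries and the two sp3 centres of the cycloadduct are all erased.

Key step: step 12

Remark: the ynol ether oxygen is carried as a benzyl ether, so that the C4' oxygen is freed by the same hydrogenolysis as ring A and the C4 methyl ether never meets a Lewis acid.
Remark: enolates and alkoxides that a base generates from a reactant are treated as forms of that reactant and are not numbered.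
Assumption: enol silyl ether geometries are left unspecified and the compounds are used as isomer mixtures, since each such double bond ends in the arene or reverts to a ketone.

**Route**

Step 1
Reactants: 1 2-methylbenzene-1,3,5-triol (2-methylphloroglucinol); 2 butanoyl chloride
Product: 3 1-(2,4,6-trihydroxy-3-methylphenyl)butan-1-one
Conditions: AlCl3 (3 equiv), PhNO2/CH2Cl2, 0 → 50 °C; aq. HCl
Reagents that add atoms: none
Why: Friedel–Crafts C-acylation of a highly activated phenol whose two free ring positions are equivalent, so one mono-ketone should form, the aluminium chelate of the product resisting a second acylation.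

Step 2
Reactants: 3 1-(2,4,6-trihydroxy-3-methylphenyl)butan-1-one
Product: 4 1-(2,6-dihydroxy-4-methoxy-3-methylphenyl)butan-1-one (aspidinol)
Conditions: MeI (1.0 equiv), K2CO3 (1.0 equiv), acetone, 20 °C
Reagents that add atoms: iodomethane, CI
Why: Williamson O-methylation in which the hydroxyl para to the acyl group is the most acidic and is not hydrogen-bonded to the ketone, so one equivalent of iodomethane should be taken up there.

Step 3
Reactants: 4 aspidinol
Product: 6 3-butanoyl-2,4-dihydroxy-6-methoxy-5-methylbenzaldehyde, via aryl iminium chloride 5 (not isolated)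
Conditions: POCl3, DMF, EtOAc, 0 → 20 °C; then H2O, 50 °C
Reagents that add atoms: N,N-dimethylformamide, CN(C)C=O; water, O
Why: Vilsmeier–Haack formylation at C5, the only unsubstituted ring carbon, which is activated by the flanking hydroxyl and methoxy groups.

Step 4
Reactants: 6 3-butanoyl-2,4-dihydroxy-6-methoxy-5-methylbenzaldehyde
Product: 7 2,4-bis(benzyloxy)-3-butanoyl-6-methoxy-5-methylbenzaldehyde
Conditions: BnBr (2.5 equiv), K2CO3, DMF, 60 °C
Reagents that add atoms: benzyl bromide, BrCc1ccccc1
Why: Williamson benzylation in which carbonate in warm DMF overcomes the hydrogen bonding of both phenols to the neighbouring carbonyl groups, the fully substituted ring leaving no site for aromatic C-benzylation.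

Step 5
Reactants: 7 2,4-bis(benzyloxy)-3-butanoyl-6-methoxy-5-methylbenzaldehyde
Product: 8 1-[2,6-bis(benzyloxy)-3-(hydroxymethyl)-4-methoxy-5-methylphenyl]butan-1-one
Conditions: NaBH4 (0.5 equiv), THF/MeOH, −20 °C
Reagents that add atoms: none
Why: Chemoselective borohydride reduction, the aldehyde being far more electrophilic than the aryl ketone that is shielded and twisted out of conjugation by two ortho benzyloxy groups.

Step 6
Reactants: 8 1-[2,6-bis(benzyloxy)-3-(hydroxymethyl)-4-methoxy-5-methylphenyl]butan-1-one
Product: 9 1-[2,6-bis(benzyloxy)-3-(bromomethyl)-4-methoxy-5-methylphenyl]butan-1-one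
Conditions: CBr4, PPh3, CH2Cl2, 0 °C; used without storage
Reagents that add atoms: tetrabromomethane, BrC(Br)(Br)Br
Why: Appel bromination converts the electron-rich benzylic alcohol under neutral conditions, avoiding the acid that could cleave benzyl ethers or ionise the product.

Step 7
Reactants: 9 ring A benzylic bromide; 10 methyl 3-oxopentanoate
Product: 11 methyl 2-{[2,4-bis(benzyloxy)-3-butanoyl-6-methoxy-5-methylphenyl]methyl}-3-oxopentanoate (racemic)
Conditions: NaH (1.4 equiv), 10 (1.5 equiv), THF, 0 °C; then 9, 0 → 20 °C
Reagents that add atoms: none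
Why: Acetoacetic-ester-type C-alkylation of the sodium enolate of a β-keto ester with a reactive benzylic bromide, excess 10 suppressing dialkylation.

Step 8
Reactants: 11 methyl 2-{[2,4-bis(benzyloxy)-3-butanoyl-6-methoxy-5-methylphenyl]methyl}-3-oxopentanoate
Product: 12 methyl 2-{[2,4-bis(benzyloxy)-3-butanoyl-6-methoxy-5-methylphenyl]methyl}-3-(trimethylsilyloxy)pent-2-enoate (E/Z mixture)
Conditions: Me3SiCl (1.5 equiv), Et3N (1.6 equiv), toluene, 20 °C; filtration under argon
Reagents that add atoms: chlorotrimethylsilane, C[Si](C)(C)Cl
Why: Amine-mediated O-silylation of the β-keto ester is the standard first stage of 1-alkoxy-1,3-bis(silyloxy)diene preparation, the much less acidic aryl ketone staying untouched and either regioisomeric enol ether leading to the same diene in step 9.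

Step 9
Reactants: 12 mono enol silyl ether
Product: 13 1-methoxy-1,3-bis(trimethylsilyloxy)penta-1,3-diene carrying at C2 the {2,4-bis(benzyloxy)-6-methoxy-5-methyl-3-[1-(trimethylsilyloxy)but-1-enyl]phenyl}methyl group (isomer mixture, used crude)
Conditions: LiN(i-Pr)2 (LDA, 2.5 equiv), THF, −78 °C; Me3SiCl (3 equiv), −78 → 0 °C; evaporation and filtration under argon
Reagents that add atoms: chlorotrimethylsilane, C[Si](C)(C)Cl
Why: Kinetic deprotonation at the γ-CH2 of the silyloxy enoate and at the α-CH2 of the butanoyl group followed by O-silylation is the standard second stage of the diene preparation and at the same time masks the ring A ketone as its enol silyl ether.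

Step 10
Reactants: 14 benzyl alcohol; 15 trichloroethene
Product: 16 benzyl (E)-1,2-dichloroethenyl ether
Conditions: KH, THF, 0 °C; then 15, 0 → 20 °C
Reagents that add atoms: none
Why: Potassium benzyloxide effects elimination of trichloroethene to dichloroethyne and adds to it (elimination–addition), the established entry to 1,2-dichlorovinyl ethers as ynol ether precursors.

Step 11
Reactants: 16 benzyl (E)-1,2-dichloroethenyl ether; 17 N-methoxy-N-methylpropanamide
Product: 19 1-(benzyloxy)pent-1-yn-3-one, via lithium (benzyloxy)ethynide 18 (not isolated)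
Conditions: n-BuLi (2.2 equiv), THF, −78 → −40 °C; then 17, −78 → 0 °C; aq. NH4Cl; rapid filtration through Et3N-deactivated silica, used at once
Reagents that add atoms: none
Why: Dehydrochlorination and chlorine–lithium exchange by n-BuLi give the lithium alkoxyacetylide, which is acylated in a Weinreb ketone synthesis whose chelated tetrahedral intermediate prevents over-addition.

Step 12
Reactants: 13 tris(silyl) diene; 19 1-(benzyloxy)pent-1-yn-3-one
Product: 21 1-[2,6-bis(benzyloxy)-3-{[4-(benzyloxy)-2,6-dihydroxy-3-methyl-5-propanoylphenyl]methyl}-4-methoxy-5-methylphenyl]butan-1-one, via cyclohexa-1,4-diene cycloadduct 20 (not isolated)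
Conditions: 19 (1.5 equiv), toluene, −20 → 25 °C; then 1 M HCl, THF, 0 → 20 °C
Reagents that add atoms: none
Why: Proposed new method: the methyl-bearing diene terminus (C4 of the pentadiene, the future C3'), the most nucleophilic carbon of a 1-alkoxy-1,3-bis(silyloxy)diene, should attack the benzyloxy-bearing alkyne carbon of 19, which remains the β-acceptor position of the push–pull ynone, and the resulting allenolate carbon α to the ketone should then bond to the methoxy(silyloxy)carbenium carbon (future C6'), either in one asynchronous (4+2) event or as a Mukaiyama–Michael addition followed by ring closure; the closest known reaction type is the Diels–Alder/aromatisation of 1-alkoxy-1-silyloxy- and 1,3-bis(silyloxy)dienes with acetylenic ketones and esters to give resorcinol derivatives, the new element being the alkoxy group on the alkyne. Ring B closes as a carbocycle in the (4+2) mode, which in the stepwise limit is a 6-exo-trig attack of the allenolate on the oxocarbenium carbon. In cycloadduct 20 the C6' methyl silyl ketal and the C3' hydrogen stand 1,4 to each other, so acid-promoted loss of methanol aromatises the ring, and the same aqueous acid cleaves the aryl silyl ethers and returns the ring A ketone from its enol silyl ether. No stereocentre is set, since C3' and C6' of 20 both become sp2. The step needs head-to-tail regioselectivity and attack on C≡C rather than C=O: the first follows from the matched polarity just described, which places the propanoyl group at C5' between two oxygens, and the second from working without a Lewis acid, which also leaves the hindered ring A enol silyl ether a spectator. The temperature is held at or below 25 °C because benzyl alkynyl ethers rearrange sigmatropically on moderate heating.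

Step 13
Reactants: 21 tris(benzyl ether) of the target
Product: 22 1-{2,6-dihydroxy-4-methoxy-3-methyl-5-[(2,4,6-trihydroxy-3-methyl-5-propanoylphenyl)methyl]phenyl}butan-1-one (target)
Conditions: H2 (1 atm), Pd/C (10% Pd on carbon), EtOAc/MeOH, 20 °C
Reagents that add atoms: none
Why: Catalytic hydrogenolysis should cleave all three aryl benzyl ethers while the hydrogen-bonded, electron-rich aryl ketones, the diarylmethane bridge and the methyl ether are inert under these mild conditions.

**Compound list**
1 | 2-methylbenzene-1,3,5-triol (2-methylphloroglucinol) | Cc1c(O)cc(O)cc1O | starting material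
2 | butanoyl chloride | CCCC(=O)Cl | starting material
3 | 1-(2,4,6-trihydroxy-3-methylphenyl)butan-1-one | CCCC(=O)c1c(O)c(C)c(O)cc1O | intermediate
4 | 1-(2,6-dihydroxy-4-methoxy-3-methylphenyl)butan-1-one (aspidinol) | CCCC(=O)c1c(O)c(C)c(OC)cc1O | intermediate
5 | N-[(3-butanoyl-2,4-dihydroxy-6-methoxy-5-methylphenyl)methylidene]-N-methylmethanaminium chloride | CCCC(=O)c1c(O)c(C)c(OC)c(C=[N+](C)C)c1O.[Cl-] | intermediate (not isolated)
6 | 3-butanoyl-2,4-dihydroxy-6-methoxy-5-methylbenzaldehyde | CCCC(=O)c1c(O)c(C)c(OC)c(C=O)c1O | intermediate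
7 | 2,4-bis(benzyloxy)-3-butanoyl-6-methoxy-5-methylbenzaldehyde | CCCC(=O)c1c(OCc2ccccc2)c(C)c(OC)c(C=O)c1OCc1ccccc1 | intermediate
8 | 1-[2,6-bis(benzyloxy)-3-(hydroxymethyl)-4-methoxy-5-methylphenyl]butan-1-one | CCCC(=O)c1c(OCc2ccccc2)c(C)c(OC)c(CO)c1OCc1ccccc1 | intermediate
9 | 1-[2,6-bis(benzyloxy)-3-(bromomethyl)-4-methoxy-5-methylphenyl]butan-1-one | CCCC(=O)c1c(OCc2ccccc2)c(C)c(OC)c(CBr)c1OCc1ccccc1 | intermediate
10 | methyl 3-oxopentanoate | CCC(=O)CC(=O)OC | starting material
11 | methyl 2-{[2,4-bis(benzyloxy)-3-butanoyl-6-methoxy-5-methylphenyl]methyl}-3-oxopentanoate (racemic) | CCCC(=O)c1c(OCc2ccccc2)c(C)c(OC)c(CC(C(=O)CC)C(=O)OC)c1OCc1ccccc1 | intermediate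
12 | methyl 2-{[2,4-bis(benzyloxy)-3-butanoyl-6-methoxy-5-methylphenyl]methyl}-3-(trimethylsilyloxy)pent-2-enoate (E/Z mixture) | CCCC(=O)c1c(OCc2ccccc2)c(C)c(OC)c(CC(C(=O)OC)=C(CC)O[Si](C)(C)C)c1OCc1ccccc1 | intermediate
13 | 2-{[2,4-bis(benzyloxy)-6-methoxy-5-methyl-3-(1-(trimethylsilyloxy)but-1-enyl)phenyl]methyl}-1-methoxy-1,3-bis(trimethylsilyloxy)penta-1,3-diene (isomer mixture) | CCC=C(O[Si](C)(C)C)c1c(OCc2ccccc2)c(C)c(OC)c(CC(C(O[Si](C)(C)C)=CC)=C(OC)O[Si](C)(C)C)c1OCc1ccccc1 | intermediate
14 | benzyl alcohol | OCc1ccccc1 | starting material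
15 | trichloroethene | ClC=C(Cl)Cl | starting material
16 | benzyl (E)-1,2-dichloroethenyl ether | Cl/C=C(/Cl)OCc1ccccc1 | intermediate
17 | N-methoxy-N-methylpropanamide | CCC(=O)N(C)OC | starting material
18 | lithium (benzyloxy)ethynide | [Li]C#COCc1ccccc1 | intermediate (not isolated)
19 | 1-(benzyloxy)pent-1-yn-3-one | CCC(=O)C#COCc1ccccc1 | intermediate
20 | cyclohexa-1,4-diene cycloadduct: C6'(OMe)(OSiMe3), C1'(CH2–ring A)=C2'(OSiMe3), C3'(H)(CH3), C4'(OBn)=C5'(propanoyl), ring A as in 13 (diastereomer mixture) | CCC=C(O[Si](C)(C)C)c1c(OCc2ccccc2)c(C)c(OC)c(CC2=C(O[Si](C)(C)C)C(C)C(OCc3ccccc3)=C(C(=O)CC)C2(OC)O[Si](C)(C)C)c1OCc1ccccc1 | intermediate (not isolated)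
21 | 1-[2,6-bis(benzyloxy)-3-{[4-(benzyloxy)-2,6-dihydroxy-3-methyl-5-propanoylphenyl]methyl}-4-methoxy-5-methylphenyl]butan-1-one | CCCC(=O)c1c(OCc2ccccc2)c(C)c(OC)c(Cc2c(O)c(C)c(OCc3ccccc3)c(C(=O)CC)c2O)c1OCc1ccccc1 | intermediate
22 | 1-{2,6-dihydroxy-4-methoxy-3-methyl-5-[(2,4,6-trihydroxy-3-methyl-5-propanoylphenyl)methyl]phenyl}butan-1-one | CCCC(=O)c1c(O)c(C)c(OC)c(Cc2c(O)c(C)c(O)c(C(=O)CC)c2O)c1O | target

**Count**
Total steps: 13. Longest linear sequence: 11 steps (steps 1–9, 12, 13); steps 10 and 11 form the two-step dienophile branch.

**Steps most likely to fail**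

Step 12. The alkoxy group may damp the electrophilicity of the alkyne so far that hydrolysis or protodesilylation of the diene, or sigmatropic rearrangement of the benzyl alkynyl ether, outruns carbon–carbon bond formation. The fallback abandons the cycloaddition and joins two preformed aromatic rings by known Mannich-base chemistry. It sets out from 4 (with 1 as second input) and returns at 22. Compound 4 with aqueous formaldehyde and dimethylamine in ethanol should give the Mannich base 1-{3-[(dimethylamino)methyl]-2,6-dihydroxy-4-methoxy-5-methylphenyl}butan-1-one F1, substitution being possible only at C5. Compound 1 is C-acylated with propanoyl chloride and AlCl3, as in step 1, to 1-(2,4,6-trihydroxy-3-methylphenyl)propan-1-one F2. Heating F1 with F2 in dioxane at about 100 °C should expel dimethylamine and alkylate the single free ring carbon of F2, which becomes C1', giving 22 directly with no protecting groups.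

Step 11. The lithiated benzyl ether may undergo Wittig-type rearrangement, the benzyl alkynyl ether may rearrange thermally, and the acyl ynol ether may hydrate to the β-keto ester during work-up or purification. The fallback changes the ynol ether to the thermally robust ethyl series and changes the endgame accordingly. It sets out from 17 and returns at 22. Commercial ethoxyethyne (C#COCC) is lithiated with n-BuLi in THF at −78 °C to lithium ethoxyethynide F3, which is acylated by 17 to 1-ethoxypent-1-yn-3-one F4. Reaction of F4 with 13 under the conditions of step 12 should pass through the ethoxy-substituted cyclohexa-1,4-diene cycloadduct F5 and give, after acidic work-up, the C4' ethyl ether 1-[2,6-bis(benzyloxy)-3-[(4-ethoxy-2,6-dihydroxy-3-methyl-5-propanoylphenyl)methyl]-4-methoxy-5-methylphenyl]butan-1-one F6. BCl3 in CH2Cl2 (−78 → 0 °C) should then cleave the two benzyl ethers and, assisted by chelation to the C5' carbonyl, the C4' ethyl ether, while the non-chelated C4 methyl ether is expected to persist, giving 22.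

Step 9. Two enolisations must be completed in one operation, and proton exchange between the ring A ketone enolate and the ester dienolate, C-silylation, or hydrolysis of the ketene acetal on handling may leave the diene incomplete. The fallback masks the ring A ketone before any strong base is used. It sets out from 11 and returns at 13, bypassing 12. Compound 11 with Me3SiOSO2CF3 (2.2 equiv) and Et3N in Et2O at 0 °C (soft enolisation) should give the bis(enol silyl ether) methyl 2-{[2,4-bis(benzyloxy)-6-methoxy-5-methyl-3-(1-(trimethylsilyloxy)but-1-enyl)phenyl]methyl}-3-(trimethylsilyloxy)pent-2-enoate F7. A single γ-deprotonation with LiN(i-Pr)2 (1.2 equiv) at −78 °C and trapping with Me3SiCl then gives 13.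

**Further compounds**
F1 | step 12 | 1-{3-[(dimethylamino)methyl]-2,6-dihydroxy-4-methoxy-5-methylphenyl}butan-1-one | CCCC(=O)c1c(O)c(C)c(OC)c(CN(C)C)c1O
F2 | step 12 | 1-(2,4,6-trihydroxy-3-methylphenyl)propan-1-one | CCC(=O)c1c(O)c(C)c(O)cc1O
F3 | step 11 | lithium ethoxyethynide | [Li]C#COCC
F4 | step 11 | 1-ethoxypent-1-yn-3-one | CCOC#CC(=O)CC
F5 | step 11 | ethoxy-substituted cyclohexa-1,4-diene cycloadduct (C4' OEt analogue of 20) | CCC=C(O[Si](C)(C)C)c1c(OCc2ccccc2)c(C)c(OC)c(CC2=C(O[Si](C)(C)C)C(C)C(OCC)=C(C(=O)CC)C2(OC)O[Si](C)(C)C)c1OCc1ccccc1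
F6 | step 11 | 1-[2,6-bis(benzyloxy)-3-[(4-ethoxy-2,6-dihydroxy-3-methyl-5-propanoylphenyl)methyl]-4-methoxy-5-methylphenyl]butan-1-one | CCCC(=O)c1c(OCc2ccccc2)c(C)c(OC)c(Cc2c(O)c(C)c(OCC)c(C(=O)CC)c2O)c1OCc1ccccc1
F7 | step 9 | methyl 2-{[2,4-bis(benzyloxy)-6-methoxy-5-methyl-3-(1-(trimethylsilyloxy)but-1-enyl)phenyl]methyl}-3-(trimethylsilyloxy)pent-2-enoate | CCC=C(O[Si](C)(C)C)c1c(OCc2ccccc2)c(C)c(OC)c(CC(C(=O)OC)=C(CC)O[Si](C)(C)C)c1OCc1ccccc1
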